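The target is 3-hydroxy-2-(3,4-dimethoxyphenyl)-7-(3-methylbut-2-enyloxy)chromen-4-one, a flavonol made of benzo ring A, pyranone ring C and aryl ring B on C2.
Enabling feature: O1, C8a, C4a and C4 of ring C are the atoms of a salicylaldehyde. The remaining C2=C3 pair is a masked alkyne bearing ring B on C2 and, on C3, an oxygen that a C–B bond can stand in for.
Retrosynthetic cuts: C3–O goes back to C3–B. Then C4–C3 and O1–C2 of ring C are cut together, followed by the C7–O–prenyl ether bond and the C(sp)–C1' bond of the arylalkyne.
Forward order: rings A and B are bought. An etherification and a Sonogashira coupling give the two fragments, ring C forms in one rhodium-catalysed oxidative annulation, and boron-to-oxygen exchange ends the route.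
Stereochemistry: there is no stereocentre and no configured double bond (the prenyl alkene carries two methyl groups), so only regiochemistry has to be controlled.

Key step: step 3

Remark: flavone numbering is used (O1, C2, C3, C4, C4a, C5 to C8, C8a, primes for ring B), and MIDA boronates are drawn without the N→B dative bond although their boron is tetracoordinate.

Step 1
Reactants: 1 2,4-dihydroxybenzaldehyde; 2 prenyl bromide (1-bromo-3-methylbut-2-ene)
Product: 3 2-hydroxy-4-(3-methylbut-2-enyloxy)benzaldehyde
Conditions: 2 (1.05 equiv), K2CO3 (1.0 equiv), acetone, reflux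
Reagents that add atoms: none
Why: Williamson ether synthesis (SN2 at the primary allylic bromide); the 2-OH is hydrogen-bonded to the formyl oxygen and is the less acidic and less nucleophilic hydroxyl, so one equivalent of mild carbonate base should ionise and alkylate only the 4-OH para to the aldehyde.

Step 2
Reactants: 4 ethynylboronic acid MIDA ester; 5 4-iodo-1,2-dimethoxybenzene
Product: 6 (3,4-dimethoxyphenyl)ethynylboronic acid MIDA ester
Conditions: PdCl2(PPh3)2 (5 mol %), CuI (10 mol %), Et3N (3 equiv), dry DMF, rt, argon
Reagents that add atoms: none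
Why: Sonogashira coupling of a terminal alkyne with an aryl iodide at room temperature, established for this alkyne building block; the MIDA-bound tetracoordinate boron has no vacant orbital for transmetalation and should stay in place as long as water is excluded.

Step 3
Reactants: 3 2-hydroxy-4-(3-methylbut-2-enyloxy)benzaldehyde; 6 (3,4-dimethoxyphenyl)ethynylboronic acid MIDA ester
Product: 7 3',4'-dimethoxy-7-(3-methylbut-2-enyloxy)flavon-3-ylboronic acid MIDA ester
Conditions: [Cp*RhCl2]2 (2.5 mol %), anhydrous Cu(OAc)2 (2.1 equiv), 4 Å MS, dry 1,4-dioxane, 80 °C, N2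
Reagents that add atoms: none
Why: Proposed new method: acetate exchange gives Cp*Rh(OAc)2 (trivalent rhodium), which binds the phenoxide of 3 and cleaves the neighbouring formyl C–H bond by concerted metalation–deprotonation to a five-membered acyl rhodacycle; alkyne 6 then inserts syn to a seven-membered rhodacycle, reductive elimination completes the C4–C3 and O1–C2 bonds, and two Cu(OAc)2 return monovalent rhodium to the trivalent state. The closest known reactions are the rhodium/copper oxidative annulation of salicylaldehydes with internal alkynes to 2,3-disubstituted chromones and the Cp*Rh annulations of benzamides and anilides that carry alkynyl MIDA boronates through with the C–B bond intact, but an acyl rhodacycle has not been joined to a borylated alkyne. Ring C closes as a formal [4+2] annulation, with O1, C8a, C4a and C4 coming from 3 and C2 and C3 from 6, the last event being reductive elimination within the seven-membered rhodacycle to the six-membered pyranone; no stereocentre is formed. The boron-bearing carbon must bond to the acyl carbon and the aryl-bearing carbon to oxygen, and two channels give this: either the acyl group migrates to the boryl carbon and leaves ring B on rhodium, where the electron-rich aryl group stabilises the vinyl–rhodium bond and the slim acyl terminus (flanked only by its oxygen, no peri C–H) repels the MIDA cage little, or the phenoxide migrates to the aryl-bearing carbon, which the dimethoxyphenyl ring and the σ-donating C–B bond make the electrophilic end of the alkyne, and acyl–vinyl C–C reductive elimination follows from the α-boryl vinylrhodium. The channel to be beaten is acyl migration to the aryl-bearing carbon, which is the orientation these alkynes adopt with aryl–rhodium bonds, so the regiochemistry of 7 has to be proven before the route goes on. Dry Cu(OAc)2, molecular sieves and a silver-free, acetate-buffered medium at 80 °C are chosen to keep the MIDA cage and the acid-labile prenyl ether intact and to hold back decarbonylation of the acyl rhodium and aromatic Claisen rearrangement, while the trisubstituted prenyl alkene is too hindered to compete with the alkyne for rhodium.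

Step 4
Reactants: 7 3',4'-dimethoxy-7-(3-methylbut-2-enyloxy)flavon-3-ylboronic acid MIDA ester
Product: 10 3-hydroxy-2-(3,4-dimethoxyphenyl)-7-(3-methylbut-2-enyloxy)chromen-4-one (target), via flavon-3-ylboronic acid 8 (not isolated), via flavon-3-yl dihydrogen borate 9 (not isolated)
Conditions: 30% aq H2O2 (5 equiv), 1 M aq NaOH (3 equiv), THF, 0 °C to rt
Reagents that add atoms: hydrogen peroxide, OO (the C3–O oxygen of 9 and 10); water, O (the B–OH oxygens of 8 and 9 only)
Why: Standard boronate oxidation, in which hydroxide opens the MIDA cage to 8, hydroperoxide adds to the now tricoordinate boron, C3 migrates from boron to oxygen to give 9 and hydrolysis frees the 3-OH; peroxide present from the start should let oxidation outrun protodeboronation, and the electron-rich prenyl alkene and the aryl ethers are inert to nucleophilic peroxide.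

Compound list
1 | 2,4-dihydroxybenzaldehyde | O=Cc1ccc(O)cc1O | starting material
2 | prenyl bromide (1-bromo-3-methylbut-2-ene) | CC(C)=CCBr | starting material
3 | 2-hydroxy-4-(3-methylbut-2-enyloxy)benzaldehyde | CC(C)=CCOc1ccc(C=O)c(O)c1 | intermediate
4 | ethynylboronic acid MIDA ester | C#CB1OC(=O)CN(C)CC(=O)O1 | starting material
5 | 4-iodo-1,2-dimethoxybenzene | COc1ccc(I)cc1OC | starting material
6 | (3,4-dimethoxyphenyl)ethynylboronic acid MIDA ester | CN1CC(=O)OB(C#Cc2ccc(OC)c(OC)c2)OC(=O)C1 | intermediate
7 | 3',4'-dimethoxy-7-(3-methylbut-2-enyloxy)flavon-3-ylboronic acid MIDA ester | CN1CC(=O)OB(c2c(-c3ccc(OC)c(OC)c3)oc3cc(OCC=C(C)C)ccc3c2=O)OC(=O)C1 | intermediate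
8 | 3',4'-dimethoxy-7-(3-methylbut-2-enyloxy)flavon-3-ylboronic acid (not isolated) | OB(O)c1c(-c2ccc(OC)c(OC)c2)oc2cc(OCC=C(C)C)ccc2c1=O | intermediate
9 | 3',4'-dimethoxy-7-(3-methylbut-2-enyloxy)flavon-3-yl dihydrogen borate (not isolated) | OB(O)Oc1c(-c2ccc(OC)c(OC)c2)oc2cc(OCC=C(C)C)ccc2c1=O | intermediate
10 | 3-hydroxy-2-(3,4-dimethoxyphenyl)-7-(3-methylbut-2-enyloxy)chromen-4-one | COc1ccc(-c2oc3cc(OCC=C(C)C)ccc3c(=O)c2O)cc1OC | target

Total step count: 4. Longest linear sequence: 3 steps (steps 1, 3, 4 or steps 2, 3, 4).

Steps most likely to fail

Step 3 is the riskiest.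
- **What may go wrong:** the alkyne may insert in the reversed sense, so that boron ends next to O1. The acyl rhodium may lose CO. The MIDA cage may also hydrolyse, followed by copper-mediated dimerisation of the alkyne.
- **Fallback:** known chemistry that sets out from 3 and returns at 8. Dimethylsulfoxonium methylide (from Me3S(O)I and KOtBu, THF, reflux) is acylated with commercial 3,4-dimethoxybenzoyl chloride to the aroyl sulfoxonium ylide 1-(3,4-dimethoxyphenyl)-2-(dimethyloxosulfuranylidene)ethanone F1.
- Aldehyde 3 and F1 are then annulated under [Cp*RhCl2]2/AgSbF6/NaOAc in DCE at 80 °C. This is a known redox-neutral flavone synthesis in which the acyl rhodacycle takes up the ylide carbon as C3.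
- The resulting 1-(2-hydroxy-4-prenyloxyphenyl)-3-(3,4-dimethoxyphenyl)propane-1,3-dione F2 cyclodehydrates in the flask to 3',4'-dimethoxy-7-prenyloxyflavone F3. C4–C3 and O1–C2 are again the bonds made, and the connectivity of the ylide fixes the regiochemistry.
- LDA (THF, −78 °C) removes the C3 proton to give the 3-lithioflavone F4. B(OMe)3 traps it as dimethyl flavon-3-ylboronate F5, and the aqueous quench delivers boronic acid 8, which is oxidised as in step 4.

Step 4 is the second risk.
- **What may go wrong:** the liberated boronic acid may protodeboronate. Hydroxide may attack C2 and open ring C, or nucleophilic epoxidation of C2=C3 may occur before the boron-to-oxygen migration.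
- **Fallback:** a boron-free route that sets out from 2 and returns at 10. Prenyl bromide 2 alkylates the 4-OH of commercial 2,4-dihydroxyacetophenone (K2CO3, acetone, reflux) to 2-hydroxy-4-prenyloxyacetophenone F6.
- Claisen–Schmidt condensation with commercial 3,4-dimethoxybenzaldehyde (KOH, EtOH, rt) gives (E)-2'-hydroxy-3,4-dimethoxy-4'-prenyloxychalcone F7.
- Algar–Flynn–Oyamada oxidation (30% H2O2, aq NaOH, MeOH, 0 °C to rt) closes ring C and installs the 3-OH in one operation, giving 10.

Step 2 is the third risk.
- **What may go wrong:** the terminal alkyne may homocouple oxidatively at copper, and the amine together with traces of water may strip the MIDA cage.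
- **Fallback:** a route that sets out from 5, returns at 6, and attaches boron after the C(sp)–C(aryl) bond instead of before it. Iodide 5 is coupled with trimethylsilylacetylene (PdCl2(PPh3)2, CuI, Et3N, rt) to [(3,4-dimethoxyphenyl)ethynyl]trimethylsilane F8.
- K2CO3 in MeOH removes silicon to give 4-ethynyl-1,2-dimethoxybenzene F9, and n-BuLi (THF, −78 °C) gives lithium (3,4-dimethoxyphenyl)acetylide F10.
- B(OiPr)3 converts F10 into lithium triisopropoxy[(3,4-dimethoxyphenyl)ethynyl]borate F11. Adding F11 to N-methyliminodiacetic acid in DMSO at 115 °C exchanges the ligands on boron and gives 6.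

Further compounds
F1 | step 3 | 1-(3,4-dimethoxyphenyl)-2-(dimethyloxosulfuranylidene)ethanone | COc1ccc(C(=O)C=S(C)(C)=O)cc1OC
F2 | step 3 | 1-(2-hydroxy-4-prenyloxyphenyl)-3-(3,4-dimethoxyphenyl)propane-1,3-dione | COc1ccc(C(=O)CC(=O)c2ccc(OCC=C(C)C)cc2O)cc1OC
F3 | step 3 | 3',4'-dimethoxy-7-prenyloxyflavone | COc1ccc(-c2cc(=O)c3ccc(OCC=C(C)C)cc3o2)cc1OC
F4 | step 3 | 3-lithio-3',4'-dimethoxy-7-prenyloxyflavone | [Li]c1c(-c2ccc(OC)c(OC)c2)oc2cc(OCC=C(C)C)ccc2c1=O
F5 | step 3 | dimethyl 3',4'-dimethoxy-7-prenyloxyflavon-3-ylboronate | COB(OC)c1c(-c2ccc(OC)c(OC)c2)oc2cc(OCC=C(C)C)ccc2c1=O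
F6 | step 4 | 2-hydroxy-4-prenyloxyacetophenone | CC(=O)c1ccc(OCC=C(C)C)cc1O
F7 | step 4 | (E)-2'-hydroxy-3,4-dimethoxy-4'-prenyloxychalcone | COc1ccc(/C=C/C(=O)c2ccc(OCC=C(C)C)cc2O)cc1OC
F8 | step 2 | [(3,4-dimethoxyphenyl)ethynyl]trimethylsilane | COc1ccc(C#C[Si](C)(C)C)cc1OC
F9 | step 2 | 4-ethynyl-1,2-dimethoxybenzene | C#Cc1ccc(OC)c(OC)c1
F10 | step 2 | lithium (3,4-dimethoxyphenyl)acetylide | [Li]C#Cc1ccc(OC)c(OC)c1
F11 | step 2 | lithium triisopropoxy[(3,4-dimethoxyphenyl)ethynyl]borate | [Li+].COc1ccc(C#C[B-](OC(C)C)(OC(C)C)OC(C)C)cc1OC
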